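The numbers in the tables come from a simulation with made-up constants.

| flask | substrate | first nucleophile | second nucleophile | protic impurity | temperature | remark | time |
|---|---|---|---|---|---|---|---|
| Friday's | 0.10 M | 0.27 M | 0.18 M | 0.030 M | −20 °C | run made earlier |  |
| Wednesday's | 0.10 M | 0.45 M | 0.18 M | 0.030 M | 20 °C | run made earlier |  |
| Tuesday's | 0.10 M | 0.20 M | 0.18 M | 0.064 M | −20 °C | run made earlier |  |
| alder | 0.10 M | 0.400 M | 0.180 M | 0.0300 M | 55 °C |  | 2.5 h |
| ash | 0.10 M | 0.200 M | 0.180 M | 0.100 M | −15 °C |  | 2.5 h |
| larch | 0.10 M | 0.200 M | 0.180 M | 0.0300 M | 25 °C |  | 2.5 h |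
| maple | 0.025 M | 0.200 M | 0.180 M | 0.0300 M | 5 °C |  | 2.5 h |

| run | time / h | target / % | other capture product / % |
|---|---|---|---|
| Friday's | 4.00 | 3.1 | 1.5 |
| Friday's | 8.00 | 6.7 | 3.7 |
| Friday's | 12.0 | 8.4 | 5.3 |
| Friday's | 15.0 | 11.6 | 6.2 |
| Friday's | 20.0 | 16.0 | 10.3 |
| Friday's | 25.0 | 18.3 | 9.3 |
| Wednesday's | 0.417 | 30.2 | 12.3 |
| Wednesday's | 0.833 | 44.2 | 17.7 |
| Wednesday's | 1.33 | 51.3 | 25.9 |
| Wednesday's | 1.50 | 53.4 | 29.3 |
| Wednesday's | 2.00 | 56.3 | 30.5 |
| Wednesday's | 2.50 | 59.9 | 31.7 |
| Tuesday's | 2.00 | 1.4 | 1.6 |
| Tuesday's | 6.00 | 3.5 | 3.2 |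
| Tuesday's | 12.0 | 9.6 | 7.6 |
| Tuesday's | 20.0 | 12.8 | 9.1 |
| Tuesday's | 25.0 | 13.9 | 14.4 |

(readings scatter by 1 percentage point)

* all flasks from highest to lowest share of target in all that became target or other capture product, at 2.5 h (alder / ash / larch / maple)
* the same order at 20 h (alder / ash / larch / maple)
* the share of target in all that became target or other capture product of the flask you put first, at 2.5 h
* the share of target in all that became target or other capture product of the flask you put last, at 2.5 h

Start from the slowness. Friday's run, at −20 °C, captured 27.6% of its substrate in 25.0 h, a substrate half-life of 53.7 h. Ash runs near that, at −15 °C, and is read at 2.5 h, far shorter, so its share of target follows the ratio of the two nucleophiles during those hours.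

Read the selectivity factor, target over other capture product per unit of concentration ratio, from Friday's last two readings: 1.17. Then read the reagent's loss from Tuesday's run. Its product ratio is 1.26 up to 12.0 h and 0.632 afterwards. The midpoints of those stretches lie 12.5 h apart, which gives a reagent half-life of 12.5 h.

Treat quenching as pseudo-first-order in reagent and scale by the impurity charged: ash gets 8.01 h, leaving the warmer bath out. Now form the quench count, the number of reagent half-lives by quenching that fit into the time asked: 0.312.

Bound ash from above with the reagent as charged: 56.5%. Bound it from below with every capture at the end-of-window ratio: 51.1%. Tighten by taking the ratio at mid-window, since capture runs fairly evenly: 53.8%.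

The forecast gives ash > maple > alder > larch at 2.5 h and maple > alder > ash > larch at 20 h, with 54% for the first flask and 39% for the last, and says “Ash at 2.5 h has barely lost reagent”; its top value lies inside the bracket.

The flasks give ash > maple > larch > alder at 2.5 h and maple > ash > larch > alder at 20 h. Ash reaches 55.4%, inside the bracket, and alder 5.16%.

    substrate ⇌ intermediate (K = 0.0120, k = 0.167 min⁻¹, Ea = 92.0 kJ mol⁻¹, ΔH = −40.0 kJ mol⁻¹)
    first nucleophile + intermediate → target (k = 4.71 M⁻¹ min⁻¹, Ea = 39.0 kJ mol⁻¹)
    second nucleophile + intermediate → other capture product (k = 4.40 M⁻¹ min⁻¹, Ea = 41.0 kJ mol⁻¹)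
    first nucleophile + protic impurity → quenched reagent (k = 0.250 M⁻¹ min⁻¹, Ea = 50.0 kJ mol⁻¹)
    first nucleophile → decomposed reagent (k = 0.0160 min⁻¹, Ea = 96.0 kJ mol⁻¹)
    (constants at 25 °C)

In ash, quenching alone gives the first nucleophile a half-life of 11 h, the other concentrations as charged, much longer than the 2.5 h of the reading. That makes the count 0.238, smaller than the reckoned 0.312, and 84.4% of the first nucleophile stands at that time. Carry the count 0.238 to the neighbour flask, which is ash with 0.080 M of first nucleophile at the same impurity and temperature: the bracket runs from 30.5% to 34.1%, and that flask gives 33.0%.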